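The constant that tells us how to charge the north-west run is a concentration, and the early readings of the runs so far give it.

| flask | starting material | partner | free catalyst | time |
|---|---|---|---|---|
| east | 0.300 M | 0.900 M | 0.0150 M |  |
| south-east | 0.150 M | 0.750 M | 0.0150 M |  |
| north-east | 0.600 M | 0.900 M | 0.0150 M |  |
| south | 0.300 M | 1.80 M | 0.0150 M |  |
| north-west | 0.900 M | 0.900 M | 0.0450 M | 7.9 h |

| east run: time / h | east run: [starting material] / M | south-east run: time / h | south-east run: [starting material] / M | north-east run: time / h | north-east run: [starting material] / M | south run: time / h | south run: [starting material] / M |
|---|---|---|---|---|---|---|---|
| 0.32 | 0.2651 | 0.32 | 0.1336 | 0.32 | 0.5490 | 0.32 | 0.2316 |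
| 0.60 | 0.2370 | 0.60 | 0.1186 | 0.60 | 0.5081 | 0.60 | 0.1883 |
| 1.1 | 0.2035 | 1.1 | 0.1007 | 1.1 | 0.4576 | 1.1 | 0.1337 |
| 2.2 | 0.1552 | 2.2 | 0.0779 | 2.2 | 0.3812 | 2.2 | 0.0728 |
| 4.1 | 0.1226 | 4.1 | 0.0640 | 4.1 | 0.3221 | 4.1 | 0.0428 |
| 7.9 | 0.1069 | 7.9 | 0.0538 | 7.9 | 0.2872 | 7.9 | 0.0235 |

(scatter of a reading: 0.002 M)

- Overall: starting material + partner -> target, with free catalyst as catalyst.
- Constant volume, constant temperature.
- A reading of a species includes what of it is bound.
- An order is taken over about fifteen percent of the charge, up and down.

- the power of [starting material] that the first rate follows, about the charge of the east run; measure it at two percent of starting material made into target (one fixed amount of target, the same in the runs compared)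
- the power of [partner] that the first rate follows, about the charge of the east run; measure it at two percent of starting material made into target
- the south-east run starts with 0.150 M less of starting material and of partner than the east run, and with no target. Compared where both hold the same amount of starting material, once fifteen percent of what the south-east run was charged with has turned into target, is the south-east run faster, slower or alike (within a tenth)?
- starting material in the north-west run at 7.9 h, as a share of the starting material charged

Suppose that at fixed partner and free catalyst the first rate goes as S/(Sc + S), with S the reading of starting material; this shape is called saturation kinetics. The order in starting material at S is then Sc/(Sc + S). The east and north-east runs share their partner and catalyst charges. By 0.32 h the north-east run has lost 1.46 times what the east run has lost, while averaging 0.575 M against 0.283 M. Those numbers give Sc = 0.463 M, a reading that carries the scatter of 0.002 M on a loss of 0.0349 M in the east run. This Sc is the crossover concentration, the reading of starting material at which its order is 0.5.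

Our own reckoning follows from it. At two percent turned in the east run, S is 0.294 M, so the order is 0.612. At the north-west charge of 0.900 M the order is 0.340, so that flask starts well above the crossover. Going from the north-east charge to this one multiplies starting material by 1.50 but, with partner and free catalyst held, the first rate by 1.17, which is less. We therefore put the increase into free catalyst, charging 0.0450 M, which is 3.00 times the east charge. Waiting is a poor substitute, since the east run loses 0.01570 M over its last 3.80 h. Partner stays at 0.900 M, as in the east and north-east runs, so the north-west run differs from the north-east run in starting material and free catalyst and in nothing else. This is a choice of comparison, not a finding about partner: twice the partner in the south run gives 1.96 times the first loss of the east run, which points to an order near one.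

The forecast gives orders of 0.62 and 1, calls the south-east run faster, and leaves 27.5% in the north-west run, on the ground of “first-order catalyst death”. Our order of 0.612 stands slightly below its figure.

The flask gives orders of 0.63 and 1.0, the south-east run is faster, and the north-west run holds 32.4% of its charge at 7.9 h.

    free catalyst + starting material ⇌ catalyst-substrate complex, settled at all times (2.280 M⁻¹)
    catalyst-substrate complex + partner → target + free catalyst + by-product (23.47 M⁻¹ h⁻¹)
    free catalyst → spent catalyst (0.2192 h⁻¹)
    partner → lost reagent (0.2268 h⁻¹)

Early in the east run the order in free catalyst is 1.0. The 0.292 M of starting material left in the north-west run puts its order at 0.614, higher than at its charge. With 0.006000 M of target made and partner taken at order one, Sc puts the south-east rate at 0.508 of the east rate, and the flask shows 0.061 M h⁻¹ against 0.12 M h⁻¹.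

Readings and results were computed with made-up constants, and the scatter is random.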